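**Assumption:** Serpyllin is 5-hydroxy-7,8,2',3',4'-pentamethoxyflavone. The SMILES has no stereocenters, so the target is achiral and "single enantiomer" has no consequence. The only stereochemical element in the route is the E-chalcone, which is lost on cyclisation.

## Retrosynthetic overview
1. The 5-OH group is disconnected to a C5–H bond. A chromone-carbonyl-directed C5–H oxygenation (the new step) would install it on 7,8,2',3',4'-pentamethoxyflavone.
2. The γ-pyranone ring is opened by C–O disconnection (I2/DMSO oxidative cyclisation) to the 2'-hydroxychalcone.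
3. The chalcone comes from a Claisen–Schmidt aldol of 2-hydroxy-3,4-dimethoxyacetophenone and 2,3,4-trimethoxybenzaldehyde.
4. The acetophenone comes from regioselective 3,4-di-O-methylation of gallacetophenone. Ring A's 5-oxygen is thus introduced last, after the pyranone ring is formed.

## Forward route

**Step 1**
Reactants: 1 (2',3',4'-trihydroxyacetophenone, gallacetophenone)
Product: 2 (1-(2-hydroxy-3,4-dimethoxyphenyl)ethan-1-one)
Conditions: MeI (2.3 equiv), K2CO3 (3 equiv), acetone, reflux, 12 h
Reagents that add atoms: iodomethane, CI
Why: Double Williamson O-methylation occurs at the acidic 4-OH and 3-OH groups, while the 2-OH is locked in a hydrogen bond to the carbonyl and is not alkylated.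

**Step 2**
Reactants: 2 (1-(2-hydroxy-3,4-dimethoxyphenyl)ethan-1-one); 3 (2,3,4-trimethoxybenzaldehyde)
Product: 4 ((E)-1-(2-hydroxy-3,4-dimethoxyphenyl)-3-(2,3,4-trimethoxyphenyl)prop-2-en-1-one)
Conditions: 50% aq. KOH, EtOH, rt, 24 h; then 1 M HCl to pH 3
Reagents that add atoms: none
Why: Claisen–Schmidt condensation (aldol then E1cB dehydration) of the non-enolisable aldehyde with the methyl ketone gives the thermodynamically favoured E-enone.

**Step 3**
Reactants: 4 (the 2'-hydroxychalcone)
Product: 5 (7,8,2',3',4'-pentamethoxyflavone)
Conditions: I2 (0.2 equiv), DMSO, 130 °C, 3 h; then aq. Na2S2O3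
Reagents that add atoms: none (catalytic I2 and DMSO are not retained)
Why: This is the I2/DMSO oxidative cyclisation. Iodination, intramolecular phenoxide oxa-Michael addition to a flavanone or iodoflavanone, and elimination of HI (with I2 regenerated by DMSO) give the flavone, and the E-geometry is lost.

**Step 4 (key step)**
Reactants: 5 (7,8,2',3',4'-pentamethoxyflavone)
Product: 6 (5-trifluoroacetoxy-7,8,2',3',4'-pentamethoxyflavone)
Conditions: [RuCl2(p-cymene)]2 (5 mol%), PhI(OAc)2 (2 equiv), TFA/TFAA (4:1), 80 °C, 12 h, N2
Reagents that add atoms: trifluoroacetic acid, OC(=O)C(F)(F)F (the source of the C5–O oxygen, as CF3CO2–); PhI(OAc)2, CC(=O)OI(OC(C)=O)c1ccccc1 (oxidant, only iodobenzene and AcOH leave); TFAA, O=C(OC(=O)C(F)(F)F)C(F)(F)F (keeps the medium anhydrous and regenerates trifluoroacetate)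
Why: Proposed new method: The chromone C4=O directs carboxylate-assisted (CMD) ruthenation of the peri C5–H bond, forming a five-membered oxaruthenacycle. PhI(OCOCF3)2 formed in situ oxidises Ru(II) to Ru(IV), and C–O reductive elimination gives the aryl trifluoroacetate. Ring A's C6–H is not directed, and the B-ring C6'–H would need a disfavoured seven-membered metallacycle. The closest known reactions are the Ru(II)-catalysed ketone-directed ortho-C–H hydroxylation of aryl ketones and the chromone-C4=O-directed C5–H functionalisations (alkenylation, amidation). Oxygenation of a fully methoxylated flavone at the peri position has not been shown. This step forms the C5–O bond and sets the 5-oxygenation regiochemistry; it creates no stereocenter.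

**Step 5**
Reactants: 6 (the 5-trifluoroacetate)
Product: 7 (Serpyllin, 5-hydroxy-7,8,2',3',4'-pentamethoxyflavone)
Conditions: K2CO3 (1.5 equiv), MeOH, rt, 30 min; then 1 M HCl to pH 4
Reagents that add atoms: none (the methanol is not retained; it leaves as CF3CO2Me)
Why: The peri aryl trifluoroacetate is a very labile activated ester and is cleaved by methanolysis. The methyl ethers, the pyranone and the aryl ring are untouched, and the chelated 5-OH is released.

## Compound list
1 | 2',3',4'-trihydroxyacetophenone (gallacetophenone) | CC(=O)c1ccc(O)c(O)c1O | starting material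
2 | 2'-hydroxy-3',4'-dimethoxyacetophenone | CC(=O)c1ccc(OC)c(OC)c1O | intermediate
3 | 2,3,4-trimethoxybenzaldehyde | O=Cc1ccc(OC)c(OC)c1OC | starting material
4 | (E)-2'-hydroxy-3',4',2,3,4-pentamethoxychalcone | COc1ccc(/C=C/C(=O)c2ccc(OC)c(OC)c2O)c(OC)c1OC | intermediate
5 | 7,8,2',3',4'-pentamethoxyflavone | COc1ccc(-c2cc(=O)c3ccc(OC)c(OC)c3o2)c(OC)c1OC | intermediate
6 | 5-trifluoroacetoxy-7,8,2',3',4'-pentamethoxyflavone | COc1ccc(-c2cc(=O)c3c(OC(=O)C(F)(F)F)cc(OC)c(OC)c3o2)c(OC)c1OC | intermediate
7 | Serpyllin (5-hydroxy-7,8,2',3',4'-pentamethoxyflavone) | COc1ccc(-c2cc(=O)c3c(O)cc(OC)c(OC)c3o2)c(OC)c1OC | target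

**Total steps:** 5. **Longest linear sequence:** 5 steps (1 → 2 → 4 → 5 → 6 → 7 is counted as steps 1, 2, 3, 4, 5).

## Three steps most likely to fail
1. **Step 4 (proposed new C5–H oxygenation).** The electron-rich 2,3,4-trimethoxyphenyl ring may be oxidised by the hypervalent iodine reagent, or C5 reactivity may be low.
   - Fallback (known chemistry): use 2-hydroxy-3,4,6-trimethoxyacetophenone in the same Claisen–Schmidt and I2/DMSO sequence to give 5,7,8,2',3',4'-hexamethoxyflavone. Then remove the peri 5-OMe selectively with BCl3 in CH2Cl2 (–78 → 0 °C) to give Serpyllin.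
2. **Step 3 (I2/DMSO cyclisation).** Electrophilic aryl iodination of the electron-rich B ring or ring A may compete, or the reaction may stall at the flavanone.
   - Fallback: use the Baker–Venkataraman route. Acylate 2 with 2,3,4-trimethoxybenzoyl chloride (pyridine), rearrange with KOH/pyridine to the 1,3-diketone, and cyclodehydrate with AcOH/H2SO4 to give 5.
3. **Step 1 (regioselective di-O-methylation).** Over-methylation at the 2-OH or under-methylation would give mixtures.
   - Fallback: make 2 by a different approach. Acetylate 2,3-dimethoxyphenol and perform a BF3·OEt2-mediated Fries rearrangement, which gives the ortho-acyl product, 2-hydroxy-3,4-dimethoxyacetophenone.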